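Don't take Monday's flask for slow: its slowness is an ending, and you can read that in powers of ten. Here is what you inherit:

in all of them: Sub 0.10 M; Sub2 0.10 M; Kat 20 mM

| flask | Rgt | Rgt2 | remark | time |
|---|---|---|---|---|
| Monday's | 0.22 M | 13 mM | the very flask that is asked about, followed so far |  |
| Tuesday's | 0.22 M | 8.7 mM | run made earlier |  |
| flask | 0.220 M | 13 mM |  | 1.0 h |

| run | time / min | Sub / % | Tgt2 / % |
|---|---|---|---|
| Monday's | 2.00 | 28.8 | 26.2 |
| Monday's | 3.00 | 26.5 | 29.9 |
| Monday's | 5.00 | 23.3 | 34.8 |
| Monday's | 8.00 | 21.9 | 39.8 |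
| Monday's | 15.0 | 21.3 | 40.9 |
| Monday's | 25.0 | 20.2 | 43.3 |
| Tuesday's | 3.00 | 22.6 | 35.7 |
| Tuesday's | 8.00 | 19.1 | 44.5 |
| Tuesday's | 15.0 | 17.5 | 46.1 |
| Tuesday's | 25.0 | 17.0 | 47.2 |
| Tuesday's | 30.0 | 16.7 | 47.1 |
| Tuesday's | 40.0 | 16.2 | 46.4 |

(each reading ± 0.5 percentage points)

- Kat is single-handed; Sub and Sub2 are mirror images of each other, charged as a racemate, each of them at the stated concentration
- the reaction counts as stopped when no species that holds the Sub and Sub2 together changes by six tenths of a point or more over the second half of the time

- at 1.0 h, what has stopped the reaction, if anything has (forward and back rates have come level / it is still moving / no working catalyst is left / Rgt has run out first / all of Sub has reacted)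
- how much of the Sub and Sub2 together has reacted by 1.0 h
- how much Tgt2 there is at 1.0 h, in percent of the Sub and Sub2 together charged
- how much Sub2 there is at 1.0 h, in percent of the Sub and Sub2 together charged

In Monday's flask Tgt2 gains 3.7 percentage points in 1.00 min early on, but 2.4 points in 10.0 min late. The rate therefore falls by 1.19 powers of ten in 17.5 min:

17.5 min / 1.19 = 14.7 min

That is the decade time, the minutes in which the rate of Tgt2 gain falls one power of ten. Extrapolate the late rate to the half hour, multiply by the decade time and divide by 2.30, and you have the gain to expect after the half hour, if the fall keeps that pace: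

0.32 points

That is less than the scatter of 0.5 points, so I call Monday's flask stopped; don't extend the hour. At the 25.0 min reading Sub plus Tgt2 is 63.5%, more than the Sub charged, half of the total, so material charged as Sub2 has reached Sub or Tgt2. I read that as Sub and Sub2 passing into each other, and as mirror images they should then come level, so I expect Sub2 near the 20.2% read for Sub and conversion near 59.6%. My guess for what gave out is Rgt.

The forecast differs: it is still moving, conversion 77%, Tgt2 45%, Sub2 5%, since “Sub is still dropping about 0.07–0.1 points/min”.

The flask gives Rgt has run out first, conversion 60.2%, Tgt2 43.3%, Sub2 19.9%.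

    Rgt + Kat + Sub → Kat + Tgt2 (k = 5.20 M⁻² s⁻¹)
    Rgt + Kat + Sub2 → Kat + Tgt3 (k = 1.80 M⁻² s⁻¹)
    Sub ⇌ Sub2 (k = 0.00680 s⁻¹)
    2 Rgt → Tgt (k = 0.0220 M⁻¹ s⁻¹)
    Kat + Rgt2 ⇌ Kat.Rgt2, settled at all times (K = 450 M⁻¹)

In this flask Rgt, the limiting reagent, stands at 0% of its charge at 1.00 h, less than the 40% of Sub left, after falling one power of ten every 13.1 min on average from 0.100 h to 0.500 h. The half-life of Sub by its forward step to Sub2 alone, 1.7 min, is short against the hour, and Sub and Sub2 stand at 19.9% and 19.9%. Carrying 14.7 min onto Tuesday's run from its 15.0 min reading gives Tgt2 46.9%, and at the time of its last reading, without the scatter, that run holds 47.0%.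

The numbers in the tables were computed with made-up constants; scatter was added.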